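Ring A is the quinic unit with the free tertiary hydroxyl, ring B the one with the free carboxyl (quinic acid numbering, C7 = carboxyl carbon). Everything rests on cutting ring B at C1B–C6B and C2B–C3B: C1B is quaternary, carries O1B (acylated by C7A) and C7B, and lies between the methylenes C2B and C6B, the pattern left by a 2-acyloxyacrylate dienophile. One catalyst-controlled Diels–Alder reaction of buta-1,3-diene with the allyl acrylate bearing the protected ring A acyl group on its enol oxygen closes ring B and sets C1B with the hindered tertiary ester already in place. C1B then relays its configuration to C5B, C4B and C3B through a bridging lactone.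

Key step: step 10

Remark on the stereochemistry: both quinic units of the target have the ent-quinic configuration (mirror image of natural (−)-quinic acid: O1, O3 and O4 on one ring face, O5 and C7 on the other), so neither is taken from the natural acid. "ent-Quinide" means the C7→O5 lactone; "ring A acyl" means the 3,4-O-isopropylidene-1,5-bis-O-triethylsilyl-ent-quinoyl group.

Remark on step 10: one calibration run with the 2-acyloxyacrylate settles the choice of catalyst enantiomer.

Step 1
Reactants: 1 (S)-lactic acid; 2 pivalaldehyde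
Product: 3 (2S,5S)-2-tert-butyl-5-methyl-1,3-dioxolan-4-one
Conditions: TsOH·H2O (cat.), pentane, reflux, azeotropic water removal; recrystallisation (pentane/Et2O, −78 °C)
Reagents that add atoms: none
Why: Acid-catalysed acetalisation under water removal favours the cis acetal, so the lactate stereocentre fixes the new acetal carbon C2 as S, and crystallisation should remove the minor trans isomer.

Step 2
Reactants: 3 (2S,5S)-2-tert-butyl-5-methyl-1,3-dioxolan-4-one
Product: 5 (S)-2-tert-butyl-5-methylene-1,3-dioxolan-4-one, via bromo-dioxolanone 4 (not isolated)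
Conditions: NBS, AIBN (cat.), cyclohexane, reflux; filter; then Et3N, Et2O, 0 °C to rt
Reagents that add atoms: none
Why: Wohl–Ziegler bromination at the captodative C5–H followed by E2 dehydrobromination toward the methyl group gives the exocyclic enol ester, while the acetal stereocentre is not touched.

Step 3
Reactants: 5 (S)-2-tert-butyl-5-methylene-1,3-dioxolan-4-one; 6 buta-1,3-diene
Product: 7 (2S,5R)-2-tert-butyl-1,3-dioxaspiro[4.5]dec-7-en-4-one
Conditions: 6 (excess), BHT (cat.), toluene, 100 °C, sealed tube
Reagents that add atoms: none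
Why: Thermal Diels–Alder reaction of this chiral 2-hydroxyacrylate equivalent, in which the diene adds to the alkene face opposite the tert-butyl group, so the acetal centre sets the spiro carbon (the later C1A) as R.

Step 4
Reactants: 7 (2S,5R)-2-tert-butyl-1,3-dioxaspiro[4.5]dec-7-en-4-one
Product: 9 (1R,4S,5S)-1-hydroxy-4-iodo-6-oxabicyclo[3.2.1]octan-7-one, via lithium hydroxy-carboxylate 8 (not isolated)
Conditions: LiOH·H2O, THF/H2O, 0 °C to rt; Et2O wash; then NaHCO3, KI, I2, H2O/CH2Cl2, 0 °C to rt, dark
Reagents that add atoms: lithium hydroxide, [Li+].[OH-]; iodine, II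
Why: Ester saponification of the dioxolanone followed by kinetic iodolactonisation: the C7A carboxylate can reach only C5A and only on its own ring face (5-exo opening of the iodonium ion), so C1A fixes C5A (oxygen cis to C7A) and, through anti addition, C4A (iodine trans to that oxygen).

Step 5
Reactants: 9 (1R,4S,5S)-1-hydroxy-4-iodo-6-oxabicyclo[3.2.1]octan-7-one
Product: 10 (1R,5S)-1-hydroxy-6-oxabicyclo[3.2.1]oct-3-en-7-one
Conditions: DBU, toluene, 90 °C
Reagents that add atoms: none
Why: E2 dehydroiodination, in which only the axial hydrogen on C3A is antiperiplanar to the axial C4A–I bond, should give the C3A=C4A alkene and leave C1A and C5A untouched.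

Step 6
Reactants: 10 (1R,5S)-1-hydroxy-6-oxabicyclo[3.2.1]oct-3-en-7-one
Product: 12 ent-3,4-O-isopropylidenequinide, via triol lactone 11 (not isolated)
Conditions: OsO4 (2 mol %), NMO, acetone/H2O, rt; Na2SO3; evaporate; then 2,2-dimethoxypropane, TsOH·H2O (cat.), acetone, rt
Reagents that add atoms: N-methylmorpholine N-oxide, C[N+]1([O-])CCOCC1; water, O (both oxygens are passed on by OsO4); 2,2-dimethoxypropane, COC(C)(C)OC
Why: Catalytic OsO4/NMO syn-dihydroxylation takes place on the alkene face turned away from the lactone bridge, which sets C3A and C4A (both oxygens trans to O5A), and acid-catalysed transketalisation then locks the cis-diol as the acetonide.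

Step 7
Reactants: 12 ent-3,4-O-isopropylidenequinide
Product: 15 3,4-O-isopropylidene-1,5-bis-O-triethylsilyl-ent-quinic acid, via lithium carboxylate 13 (not isolated), via tris-silyl ester 14 (not isolated)
Conditions: LiOH·H2O (1.05 equiv), THF/H2O, 0 °C to rt; evaporate, toluene azeotrope; TESOTf (3.5 equiv), 2,6-lutidine, CH2Cl2, −78 to 0 °C; then K2CO3 (cat.), MeOH/THF/H2O, 0 °C; NaH2PO4 buffer (pH 5)
Reagents that add atoms: lithium hydroxide, [Li+].[OH-]; triethylsilyl triflate, CC[Si](CC)(CC)OS(=O)(=O)C(F)(F)F
Why: Lactone saponification, exhaustive silylation with the silyl triflate (reactive enough for the tertiary O1A) and mild solvolysis of the labile silyl ester are standard operations and involve no stereocentre.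

Step 8
Reactants: 16 pyruvic acid; 17 allyl alcohol
Product: 18 allyl pyruvate
Conditions: TsOH·H2O (cat.), toluene, reflux, azeotropic water removal; distillation
Reagents that add atoms: none
Why: Fischer esterification driven by removal of water is the standard access to simple pyruvate esters.

Step 9
Reactants: 15 3,4-O-isopropylidene-1,5-bis-O-triethylsilyl-ent-quinic acid; 18 allyl pyruvate
Product: 20 allyl 2-[(ring A acyl)oxy]prop-2-enoate, via acid chloride 19 (not isolated)
Conditions: 1-chloro-N,N,2-trimethylprop-1-en-1-amine, CH2Cl2, 0 °C to rt; then 18 (3 equiv, slow addition), Et3N, DMAP (cat.), CH2Cl2, −20 °C to rt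
Reagents that add atoms: none
Why: The acid chloride is made under neutral conditions that spare silyl ethers and acetonide and, having no α-hydrogen and hence no ketene pathway, should O-acylate the amine-generated pyruvate enolate (enol ester formation from a pyruvate ester, an acyl chloride and a tertiary amine).

Step 10
Reactants: 20 allyl 2-[(ring A acyl)oxy]prop-2-enoate; 6 buta-1,3-diene
Product: 21 allyl (R)-1-[(ring A acyl)oxy]cyclohex-3-ene-1-carboxylate
Conditions: 1-(2-methylphenyl)-3,3-diphenyltetrahydro-1H,3H-pyrrolo[1,2-c][1,3,2]oxazaborole (24 mol %, whichever enantiomer leads to R at C1B), HN(SO2CF3)2 (20 mol %), 6 (excess), CH2Cl2, −40 °C to rt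
Reagents that add atoms: none
Why: Proposed new method: chiral oxazaborolidinium catalysis has not been demonstrated for 2-acyloxyacrylate esters, but the cation is expected to bind the allyl ester carbonyl of the captodative alkene as it binds simple acrylates, lowering the LUMO and screening one alkene face. The bond reorganisation is a one-step suprafacial [4+2] cycloaddition; the closest known reactions are the thermal Diels–Alder addition of butadiene to 2-acetoxyacrylates and the oxazaborolidinium-catalysed addition of butadiene to 2,2,2-trifluoroethyl acrylate. Ring B is closed by cycloaddition as a six-membered carbocycle, C1B–C6B and C2B–C3B forming together while O1B already carries the ring A acyl group. The single new stereocentre C1B should be set R by the catalyst, since the ring A stereocentres are too far away to bias the faces; the catalyst enantiomer is chosen so that the face it exposes corresponds to this configuration. With a symmetrical, unsubstituted diene there is no regiochemical or endo/exo question, so facial selectivity is the only selectivity required, and the allyl alkene is not a competent dienophile. A slight excess of the oxazaborolidine over the acid activator keeps the medium free of protic acid for the silyl ethers and the acetonide.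

Step 11
Reactants: 21 allyl (R)-1-[(ring A acyl)oxy]cyclohex-3-ene-1-carboxylate
Product: 22 (R)-1-[(ring A acyl)oxy]cyclohex-3-ene-1-carboxylic acid
Conditions: Pd(PPh3)4 (5 mol %), morpholine, THF, rt; NaH2PO4 buffer (pH 5)
Reagents that add atoms: none
Why: Tsuji–Trost deallylation through a π-allyl palladium complex trapped by morpholine frees the acid under neutral conditions that leave the hindered inter-ring ester, the silyl ethers and the acetonide alone.

Step 12
Reactants: 22 (R)-1-[(ring A acyl)oxy]cyclohex-3-ene-1-carboxylic acid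
Product: 23 (1R,4S,5S)-4-iodo-7-oxo-6-oxabicyclo[3.2.1]octan-1-yl ester of 15
Conditions: I2, KI, NaHCO3, THF/H2O, 0 °C, dark
Reagents that add atoms: iodine, II
Why: Iodolactonisation as in step 4: the C7B carboxylate reaches C5B only on its own face, so C1B sets C5B (oxygen cis to C7B) and, by anti addition, C4B (iodine trans to O5B).

Step 13
Reactants: 23 ring B iodolactone
Product: 24 (1R,5S)-7-oxo-6-oxabicyclo[3.2.1]oct-3-en-1-yl ester of 15
Conditions: DBU, toluene, 80 °C
Reagents that add atoms: none
Why: E2 dehydroiodination through the antiperiplanar axial hydrogen on C3B gives the C3B=C4B alkene, since the bridgehead hydrogen on C5B is not aligned and no other acidic site is present.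

Step 14
Reactants: 24 ring B unsaturated lactone
Product: 25 (1R,3S,4S,5S)-3,4-dihydroxy-7-oxo-6-oxabicyclo[3.2.1]octan-1-yl ester of 15
Conditions: OsO4 (2 mol %), NMO, acetone/H2O, rt
Reagents that add atoms: N-methylmorpholine N-oxide, C[N+]1([O-])CCOCC1; water, O (both oxygens are passed on by OsO4)
Why: Catalytic OsO4/NMO syn-dihydroxylation from the face opposite the lactone bridge sets C3B and C4B (both hydroxyls trans to O5B), completing the ent-quinide configuration of ring B.

Step 15
Reactants: 25 ring B diol lactone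
Product: 26 tetraol (O1A–H, O5A–H, O3B–H and O4B–H free; acetonide and lactone kept)
Conditions: HF·pyridine, pyridine, THF, 0 °C to rt
Reagents that add atoms: none
Why: Buffered fluoride-mediated desilylation removes both triethylsilyl ethers without the basic conditions that could start acyl migration or lactone opening, and leaves the acetonide.

Step 16
Reactants: 27 caffeic acid
Product: 28 3,4-di-O-acetylcaffeic acid
Conditions: Ac2O, pyridine, DMAP (cat.), rt; then H2O
Reagents that add atoms: acetic anhydride, CC(=O)OC(C)=O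
Why: Phenol acetylation; any mixed anhydride at the carboxyl group is hydrolysed in the aqueous quench, and the E alkene is not affected.

Step 17
Reactants: 28 3,4-di-O-acetylcaffeic acid
Product: 29 3,4-di-O-acetylcaffeoyl chloride
Conditions: (COCl)2, DMF (cat.), CH2Cl2, 0 °C to rt
Reagents that add atoms: oxalyl chloride, O=C(Cl)C(=O)Cl
Why: DMF-catalysed acid chloride formation converts the cinnamic acid without isomerising the alkene or cleaving the aryl acetates.

Step 18
Reactants: 26 tetraol; 29 3,4-di-O-acetylcaffeoyl chloride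
Product: 30 5A-O,3B-O-bis(3,4-di-O-acetylcaffeoyl) derivative of 26
Conditions: 29 (2.2 equiv), pyridine, CH2Cl2, −20 to 0 °C
Reagents that add atoms: none
Why: Esterification with an acid chloride in pyridine should select the two unhindered equatorial secondary hydroxyls, O5A and O3B (equatorial in the bicyclic lactone), over the axial, flanked O4B and the tertiary O1A.

Step 19
Reactants: 30 protected bis-caffeoyl lactone
Product: 31 target compound
Conditions: 1 M HCl (aq)/THF 1:1, rt; lyophilisation; reversed-phase chromatography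
Reagents that add atoms: water, O
Why: Acid-catalysed hydrolysis removes the acetonide and the four aryl acetates and opens the strained bridged γ-lactone to the hydroxy acid, while the alkyl cinnamates and the hindered tertiary ester hydrolyse far more slowly, and no stereocentre is touched.

Compound list
1 | (S)-lactic acid | C[C@H](O)C(=O)O | starting material
2 | pivalaldehyde | CC(C)(C)C=O | starting material
3 | (2S,5S)-2-tert-butyl-5-methyl-1,3-dioxolan-4-one (cis) | C[C@@H]1O[C@@H](OC1=O)C(C)(C)C | intermediate
4 | (2R,5R)-5-bromo-2-tert-butyl-5-methyl-1,3-dioxolan-4-one (bromine expected trans to tert-butyl) | C[C@]1(Br)O[C@@H](OC1=O)C(C)(C)C | intermediate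
5 | (S)-2-tert-butyl-5-methylene-1,3-dioxolan-4-one | C=C1O[C@@H](OC1=O)C(C)(C)C | intermediate
6 | buta-1,3-diene | C=CC=C | starting material
7 | (2S,5R)-2-tert-butyl-1,3-dioxaspiro[4.5]dec-7-en-4-one | C1=CC[C@@](O2)(C(=O)O[C@H]2C(C)(C)C)CC1 | intermediate
8 | lithium (R)-1-hydroxycyclohex-3-ene-1-carboxylate | C1=CC[C@@](O)(C(=O)[O-])CC1.[Li+] | intermediate
9 | (1R,4S,5S)-1-hydroxy-4-iodo-6-oxabicyclo[3.2.1]octan-7-one | O=C1O[C@H]2C[C@]1(O)CC[C@@H]2I | intermediate
10 | (1R,5S)-1-hydroxy-6-oxabicyclo[3.2.1]oct-3-en-7-one | O=C1O[C@H]2C[C@]1(O)CC=C2 | intermediate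
11 | ent-quinide, (1R,3S,4S,5S)-1,3,4-trihydroxy-6-oxabicyclo[3.2.1]octan-7-one | O=C1O[C@H]2C[C@]1(O)C[C@H](O)[C@@H]2O | intermediate
12 | ent-3,4-O-isopropylidenequinide (3,4-acetonide of 11) | O=C1O[C@H]2C[C@]1(O)C[C@@H]3OC(C)(C)O[C@H]23 | intermediate
13 | lithium 3,4-O-isopropylidene-ent-quinate | O[C@H]1C[C@@](O)(C(=O)[O-])C[C@@H]2OC(C)(C)O[C@H]12.[Li+] | intermediate
14 | triethylsilyl 3,4-O-isopropylidene-1,5-bis-O-triethylsilyl-ent-quinate | CC[Si](CC)(CC)O[C@H]1C[C@@](O[Si](CC)(CC)CC)(C(=O)O[Si](CC)(CC)CC)C[C@@H]2OC(C)(C)O[C@H]12 | intermediate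
15 | 3,4-O-isopropylidene-1,5-bis-O-triethylsilyl-ent-quinic acid (ring A acid) | CC[Si](CC)(CC)O[C@H]1C[C@@](O[Si](CC)(CC)CC)(C(=O)O)C[C@@H]2OC(C)(C)O[C@H]12 | intermediate
16 | pyruvic acid | CC(=O)C(=O)O | starting material
17 | allyl alcohol | C=CCO | starting material
18 | allyl pyruvate | CC(=O)C(=O)OCC=C | intermediate
19 | ring A acid chloride (chloride of 15) | CC[Si](CC)(CC)O[C@H]1C[C@@](O[Si](CC)(CC)CC)(C(Cl)=O)C[C@@H]2OC(C)(C)O[C@H]12 | intermediate
20 | allyl 2-[(ring A acyl)oxy]prop-2-enoate | CC[Si](CC)(CC)O[C@H]1C[C@@](O[Si](CC)(CC)CC)(C(=O)OC(=C)C(=O)OCC=C)C[C@@H]2OC(C)(C)O[C@H]12 | intermediate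
21 | allyl (R)-1-[(ring A acyl)oxy]cyclohex-3-ene-1-carboxylate | CC[Si](CC)(CC)O[C@H]1C[C@@](O[Si](CC)(CC)CC)(C(=O)O[C@]3(C(=O)OCC=C)CCC=CC3)C[C@@H]2OC(C)(C)O[C@H]12 | intermediate
22 | (R)-1-[(ring A acyl)oxy]cyclohex-3-ene-1-carboxylic acid | CC[Si](CC)(CC)O[C@H]1C[C@@](O[Si](CC)(CC)CC)(C(=O)O[C@]3(C(=O)O)CCC=CC3)C[C@@H]2OC(C)(C)O[C@H]12 | intermediate
23 | (1R,4S,5S)-4-iodo-7-oxo-6-oxabicyclo[3.2.1]octan-1-yl ester of 15 (C7B→O5B lactone, iodine on C4B trans to O5B) | CC[Si](CC)(CC)O[C@H]1C[C@@](O[Si](CC)(CC)CC)(C(=O)O[C@]3(C(=O)O4)CC[C@H](I)[C@@H]4C3)C[C@@H]2OC(C)(C)O[C@H]12 | intermediate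
24 | (1R,5S)-7-oxo-6-oxabicyclo[3.2.1]oct-3-en-1-yl ester of 15 (C3B=C4B alkene) | CC[Si](CC)(CC)O[C@H]1C[C@@](O[Si](CC)(CC)CC)(C(=O)O[C@]3(C(=O)O4)CC=C[C@@H]4C3)C[C@@H]2OC(C)(C)O[C@H]12 | intermediate
25 | (1R,3S,4S,5S)-3,4-dihydroxy-7-oxo-6-oxabicyclo[3.2.1]octan-1-yl ester of 15 (ring B as 1-O-acyl-ent-quinide) | CC[Si](CC)(CC)O[C@H]1C[C@@](O[Si](CC)(CC)CC)(C(=O)O[C@]3(C(=O)O4)C[C@H](O)[C@H](O)[C@@H]4C3)C[C@@H]2OC(C)(C)O[C@H]12 | intermediate
26 | ent-quinid-1-yl 3,4-O-isopropylidene-ent-quinate (tetraol) | O[C@H]1C[C@@](O)(C(=O)O[C@]3(C(=O)O4)C[C@H](O)[C@H](O)[C@@H]4C3)C[C@@H]2OC(C)(C)O[C@H]12 | intermediate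
27 | caffeic acid | O=C(O)/C=C/c1ccc(O)c(O)c1 | starting material
28 | 3,4-di-O-acetylcaffeic acid | CC(=O)Oc1ccc(/C=C/C(=O)O)cc1OC(C)=O | intermediate
29 | 3,4-di-O-acetylcaffeoyl chloride | CC(=O)Oc1ccc(/C=C/C(Cl)=O)cc1OC(C)=O | intermediate
30 | 5A-O,3B-O-bis[(E)-3,4-diacetoxycinnamoyl] derivative of 26 | O=C(/C=C/c1ccc(OC(C)=O)c(OC(C)=O)c1)O[C@H]1C[C@@](O)(C(=O)O[C@]3(C(=O)O4)C[C@H](OC(=O)/C=C/c5ccc(OC(C)=O)c(OC(C)=O)c5)[C@H](O)[C@@H]4C3)C[C@@H]2OC(C)(C)O[C@H]12 | intermediate
31 | CNP0107948.1: 3B-O-caffeoyl-ent-quinic acid esterified at O1B by 5A-O-caffeoyl-ent-quinic acid | O=C(/C=C/c1ccc(O)c(O)c1)O[C@H]1C[C@@](O)(C(=O)O[C@]2(C(=O)O)C[C@H](OC(=O)/C=C/c3ccc(O)c(O)c3)[C@H](O)[C@@H](O)C2)C[C@H](O)[C@@H]1O | target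

Total step count: 19. Longest linear sequence: 16 steps (steps 1–7, 9–15, 18 and 19).

Steps most likely to fail

1. Step 10 (Proposed new method). The facial selectivity may be poor, the many Lewis-basic oxygens may tie up the catalyst so that turnover stops, or a silyl ether or the acetonide may be lost. Fallback (known chemistry): setting out from 20, the cycloaddition is run thermally without catalyst (excess 6, BHT, toluene, 130 °C, sealed tube), as is established for 2-acyloxyacrylates. This should give 21 together with its C1B epimer F1. Because ring A is enantiopure the two are diastereomers and are separated by chromatography, and the route is rejoined at 21.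

2. Step 9. O-Acylation by the hindered acid chloride may be slow, so that self-condensation or C-acylation of the pyruvate takes over. Fallback: setting out from 15 (through 19), DMAP-catalysed esterification with racemic allyl 3-chloro-2-hydroxypropanoate F2 gives the 2-O-acyl-3-chloropropanoate F3 as an epimer mixture. F2 is made from commercial 3-chloro-2-hydroxypropanoic acid (OC(CCl)C(=O)O) and 17 by acid-catalysed esterification. DBU (CH2Cl2, 0 °C) then eliminates HCl from F3 by an E1cB pathway and gives 20, where the route is rejoined.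

3. Step 18. Discrimination between O3B and O4B may be incomplete, or over-acylation and acyl migration may occur. Fallback: setting out from 25, Bu2SnO (toluene, reflux, water removal) gives the dibutylstannylene acetal F4, which reacts with 29 (1 equiv) at the equatorial oxygen to give the O3B mono-ester F5. HF·pyridine then removes the silyl ethers to give triol F6, and one further equivalent of 29 in pyridine at −20 °C acylates O5A to give 30, where the route is rejoined.

Further compounds
F1 | step 10 | allyl (S)-1-[(ring A acyl)oxy]cyclohex-3-ene-1-carboxylate (C1B epimer of 21) | CC[Si](CC)(CC)O[C@H]1C[C@@](O[Si](CC)(CC)CC)(C(=O)O[C@@]3(C(=O)OCC=C)CCC=CC3)C[C@@H]2OC(C)(C)O[C@H]12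
F2 | step 9 | allyl 3-chloro-2-hydroxypropanoate (racemic) | OC(CCl)C(=O)OCC=C
F3 | step 9 | allyl 3-chloro-2-[(ring A acyl)oxy]propanoate (both epimers at the chlorolactate carbon) | CC[Si](CC)(CC)O[C@H]1C[C@@](O[Si](CC)(CC)CC)(C(=O)OC(CCl)C(=O)OCC=C)C[C@@H]2OC(C)(C)O[C@H]12
F4 | step 18 | 3B,4B-O-dibutylstannylene acetal of 25 | CC[Si](CC)(CC)O[C@H]1C[C@@](O[Si](CC)(CC)CC)(C(=O)O[C@]3(C(=O)O4)C[C@H](O5)[C@H](O[Sn]5(CCCC)CCCC)[C@@H]4C3)C[C@@H]2OC(C)(C)O[C@H]12
F5 | step 18 | 3B-O-[(E)-3,4-diacetoxycinnamoyl] derivative of 25 | CC[Si](CC)(CC)O[C@H]1C[C@@](O[Si](CC)(CC)CC)(C(=O)O[C@]3(C(=O)O4)C[C@H](OC(=O)/C=C/c5ccc(OC(C)=O)c(OC(C)=O)c5)[C@H](O)[C@@H]4C3)C[C@@H]2OC(C)(C)O[C@H]12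
F6 | step 18 | 3B-O-[(E)-3,4-diacetoxycinnamoyl] derivative of 26 (O1A–H, O5A–H and O4B–H free) | O[C@H]1C[C@@](O)(C(=O)O[C@]3(C(=O)O4)C[C@H](OC(=O)/C=C/c5ccc(OC(C)=O)c(OC(C)=O)c5)[C@H](O)[C@@H]4C3)C[C@@H]2OC(C)(C)O[C@H]12
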